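The readings were computed for substances that don't exist.

Reagent stands at 1.10 equiv on the substrate, so substrate is the limiting reagent, and its balance is short: each point of substrate charged ends as product, as substrate still there, or as something unseen.

| flask | substrate | reagent | free catalyst | remark | time |
|---|---|---|---|---|---|
| Friday's | 0.062 M | 1.1 equiv (fed, over 80 s) | 5 mol% | run made earlier |  |
| flask | 0.062 M | 1.10 equiv (fed, over 80 s) | 9.9 mol% |  | 10 h |

Friday's run (percent of the substrate charged)

| time / h | substrate / % | product / % |
|---|---|---|
| 0.167 | 44 | 16 |
| 0.500 | 13 | 36 |
| 0.833 | 4 | 47 |
| 1.33 | 2 | 51 |
| 2.00 | 0 | 50 |
| 2.50 | 0 | 52 |
| 3.00 | 3 | 52 |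

(standard deviation of a reading: 1.5 percentage points)

- what was read earlier has a scatter of 1.5 percentage points, one standard deviation
- the reaction counts as stopped when no species that holds the substrate changes by six tenths of a point or more over the second half of the time
- no earlier run changes the charge of free catalyst; that part of a forecast is a guess

1. why nothing more happens at 10 h, or that something still does (forward and back rates have come level / the reagent has run out first / it is still moving / all of the substrate has reacted / no working catalyst is left)
2. how much of the substrate has reacted by 10 h
3. how much product there is at 10 h, in percent of the substrate charged

That balance gives the new flask a ceiling of 100 percent product. In Friday's run the substrate reads 0% at 2.00 h, while the product levels at about 51.3%, so the other 48.7% has gone unseen.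

The ceiling can be tightened by my own reckoning, which rests on an assumption, since Friday's run holds one loading. If the unseen path speeds up with catalyst as the product path does, the share stays at Friday's level, and that reading is taken as the floor, which is an estimate and not a strict bound. If the unseen path owes nothing to catalyst, the ratio of unseen to product falls in step with the loading. Friday's loading times unseen over product then gives 4.7 mol%, the break-even loading, the charge of free catalyst at which product and unseen loss come level. The product share is then the loading divided by loading plus break-even, which makes 67.6% at 9.9 mol%. So my estimated bracket at 10 h runs from a floor of 51.3% to a ceiling of 67.6%, and both ends carry the scatter of Friday's readings.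

The forecast says all of the substrate has reacted, with 99.5% reacted and 54% product, “perhaps higher if the side path is uncatalysed”. That stands inside the bracket, 2.7 percentage points above its floor.

The flask's answer is that all of the substrate has reacted, with 100% reacted and 64.4% product, which is 3.2 points under the estimated ceiling.

    substrate + free catalyst ⇌ catalyst intermediate A (K = 45.0 L mol⁻¹, k = 21.0 L mol⁻¹ min⁻¹)
    reagent + catalyst intermediate A → catalyst intermediate B (k = 26.0 L mol⁻¹ min⁻¹)
    catalyst intermediate C → free catalyst + product (k = 120 min⁻¹)
    catalyst intermediate B → catalyst intermediate C (k = 1.90 min⁻¹)
    2 substrate → homo dimer (k = 0.610 L mol⁻¹ min⁻¹)

The unseen loss is homo dimer: the same flask run without the path from substrate to homo dimer gives 100% product instead of 64.4%. That step holds no catalyst, which is the case the ceiling assumed. With 40 mol% of free catalyst, Friday's break-even loading of 4.7 mol% reckons 89.5% product, and the neighbour flask gives 86.9%.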